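We read this flask at 8.0 d, which is long against the 9.91 h half-life that coupling partner has by coupling alone if dissolved substrate stands at its solubility, so we ask where a molecule ends and not when it gets there.

solid substrate 1.5 M; coupling partner 1.58 M; time 8.0 d

    solid substrate ⇌ dissolved substrate, rate k1*(cs1 - [dissolved substrate]) while solid is left; crystals form when [dissolved substrate] > cs1 (cs1 = 0.92 M, k1 = 0.079 h⁻¹)
    dissolved substrate + coupling partner → target (k2 = 0.076 M⁻¹ h⁻¹)
    solid product ⇌ target, rate k3*(cs3 - [target]) while solid is left; crystals form when [target] > cs3 (cs3 = 0.53 M, k3 = 4.0 h⁻¹)
    2 coupling partner → self-condensation product (k4 = 0.010 M⁻¹ h⁻¹)
    target ⇌ isomer of the product (K5 = 0.55, k5 = 0.048 h⁻¹)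

- amounts and yields of target count solid product too
- two of one species on the left: rate k times its square, two consumed each time
- given per volume of solution although it is solid: solid substrate, solid product
- at the start none of the solid substrate is in solution
- run time (flask): 8.0 d

* how much target and solid product together there is at 8.0 d, in percent of the solid substrate charged
* the change that raises the amount of target and solid product together at 8.0 d, in percent of the solid substrate charged most ("none" if none brings more than 2 percentage points) (dusk / spring / midnight / summer / none)
* amount of target and solid product together at 8.0 d, in percent of the solid substrate charged, after midnight

- dusk: doubling the amount of coupling partner, all else as stated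
- spring: doubling the dissolution coefficient of step 1, all else as stated
- midnight: doubling the dissolution coefficient of step 3, all else as stated
- summer: doubling the solubility in step 3, all else as stated

Follow one molecule of coupling partner. We take c(dissolved substrate) at its solubility and c(coupling partner) at its charge, two rough values that pull opposite ways. Its fork is then worth 0.0699 h⁻¹ towards coupling against 0.0316 h⁻¹ towards self-condensation, so it couples with chance 68.9%. Chance times charge, over the solid substrate charged, gives 72.5%, the partner's reach: the part of the substrate that the coupling partner can carry to product.

Turn the question round. For coupling partner to stop being the limiting reagent, the reach would have to cover the whole charge, and this flask falls short of that, so we pick dusk.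

The product molecule forks too. The reach carries 1.09 M, more than the 0.822 M that saturated solution and its isomer hold, so we expect 0.292 M of isomer. Taking that off, we commit to 53.1%. The half-life set by the dissolution coefficient of solid product, 0.173 h, is short against the time, so we expect no change after midnight.

The forecast gives 45%, picks dusk, and gives 45% after midnight, since “faster crystal dissolution changes nothing because that step is already at equilibrium”. It stands below us: it allows 0.97 M of product where we allow 1.09 M.

The simulation gives 48.5%, and 48.5% after midnight, with dusk ahead at 24 percentage points. In this flask at 8.00 d, coupling partner stands at 0.0350% of its charge while dissolved substrate still holds 32.0% of the substrate charged. With solid substrate at 0%, that leaves 68.0% of the substrate charged as target and isomer of the product together, against a reach of 72.5%.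

In the neighbour with 0.95 M of coupling partner, the chance becomes 78.6% and the reach 49.8%. That carries less than saturation needs, so target and isomer share it by their equilibrium constant, which leaves 32.1% as target. The simulated neighbour gives 31.1%, with 0% of solid product.

The rate constants are invented; no experiment stands behind them.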